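Two questions stood on oak, the flask still being followed, and I wanted one number to answer both.

| flask | left-handed substrate | right-handed substrate | reagent | free catalyst | remark |
|---|---|---|---|---|---|
| oak | 0.10 M | 0.10 M | 0.30 M | 2.9 mM | the very flask that is asked about, followed so far |
| elm | 0.10 M | 0.10 M | 0.30 M | 1.9 mM | run made earlier |
| flask | 0.10 M | 0.10 M | 0.300 M | 2.9 mM |  |

- oak (time / h: left-handed product / %): 1.00: 4.2; 1.50: 5.5; 2.50: 7.9; 4.00: 11.5; 8.00: 16.8; 12.0: 21.5
- elm (time / d: left-handed product / %): 0.208: 7.8; 0.333: 12.1; 0.500: 15.6; 0.833: 20.4; 1.67: 25.2; 2.50: 27.6

(readings scatter by 1 percentage point)

- apparent order in reagent when 50 % of the left-handed substrate and right-handed substrate together are converted (percent change of the rate of making left-handed product for one percent more reagent charged)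
- factor on the rate of making left-handed product when 50 % of the left-handed substrate and right-handed substrate together are converted if free catalyst is charged twice over

Elm's last gains in left-handed product, 4.8 percentage points and then 2.4 points over equal spans, gave a fade constant λ of 0.835 d⁻¹, a rough reading given the scatter. I defined the reach D as the early mean rate of using left-handed substrate, per unit of its charge, divided by λ. For elm, read up to 0.333 d, D was 0.870, which put the left-handed ceiling at 29.1 % against 27.6 % at the last reading.

Scaled by catalyst charge, oak's D was 1.33. But that reach put oak at 18.2 % after 12.0 h, below the 21.5 % read, so one number was a rough guide.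

With both hands alike and activity fading exponentially, the rate at fixed conversion goes as D − L, where L, the log of the inverse unconverted fraction, is 0.693. Oak's order in reagent is then D/(D − L), 2.09, assuming reagent enters D as catalyst does, which is a guess. Oak's doubling factor is 3.09. Left-handed product was read and right-handed product was not, so both hands being alike stayed an assumption.

The forecast gave 1 and 2.7, noting: "Reagent order is a guess". The simulation gave 3.6 and 4.36.

    free catalyst → spent catalyst (k = 0.0290 h⁻¹)
    2 reagent → self-condensation product (k = 0.0334 L mol⁻¹ h⁻¹)
    reagent + free catalyst + right-handed substrate → free catalyst + right-handed product (k = 47.0 L² mol⁻² h⁻¹)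
    reagent + free catalyst + left-handed substrate → free catalyst + left-handed product (k = 82.4 L² mol⁻² h⁻¹)

In the flask, free catalyst had a half-life of 0.996 d against its loss to spent catalyst, shorter than the 1.3 d half-life of right-handed substrate by its step with reagent at 0.348 d, and at 6.00 d that half-life was 250 d with free catalyst at 1.54 %. At that time left-handed product stood at 35.6 %, beside the reach's ceiling of 36.8 %, and right-handed product at 25.5 %, so the two together stood at 61.1 %.

(The readings were computed with made-up constants; scatter was added.)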